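The route rests on cutting the target at O1–C2 of the tetrahydrofuran and at the CH2–O bond of the spiro-oxirane. The key step forms both in one flask from an epoxy tosylate: acid makes the C5 hydroxyl open a C2–C3 epoxide at benzylic C2 (5-endo, inversion), then base lets the liberated C3 alkoxide displace the neighbouring tosylate. It exploits the vicinal C2–O1/C3–O oxygenation of the tetrahydrofuran and treats the oxirane CH2 as a former allylic carbinol carbon, so one Sharpless epoxidation sets C2 and C3. The precursor is a cis-aryl oxiranylmethyl tosylate, made from a Z-allylic alcohol, with free C5–OH and acetate-capped phenols.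

Key step: step 16

Remark (numbering): O1, C2 (aryl), C3 (spiro), C4 (benzyl) and C5 refer to the tetrahydrofuran of the target in every intermediate; TBS = tert-butyldimethylsilyl, Ts = 4-methylbenzenesulfonyl.
Remark (assumption): the (S,S)-Et-DuPHOS rhodium catalyst is taken to give the R acid, as this catalyst class does with Stobbe half-esters; the mirror-image ligand would be used if the sense proved opposite.
Remark (design of the precursor): the C5 hydroxyl stays silylated from before the ester reduction until after tosylation, because a free 1,4-diol could not be sulfonylated selectively. The phenols are acetylated before the epoxidation, so that the epoxide is never formed on an electron-rich para-alkoxystyrene. The Z geometry is fixed by a stereodefined enol tosylate.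
Remark (materials): the benzyl ether of isovanillin, dimethyl succinate and the pinacol boronate of the vanillin-type ring are catalogue chemicals.

Step 1
Reactants: 1 3-(benzyloxy)-4-methoxybenzaldehyde; 2 dimethyl succinate
Product: 3 (E)-4-[3-(benzyloxy)-4-methoxyphenyl]-3-(methoxycarbonyl)but-3-enoic acid
Conditions: NaOMe, MeOH, reflux; aq HCl
Reagents that add atoms: none
Why: Stobbe condensation: the succinate enolate adds to the aldehyde, lactonises and opens by E1cB elimination to the alkylidene half-ester, which leaves the free acid on the CH2 arm and should favour the E alkene (any Z isomer is tolerated in step 2).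

Step 2
Reactants: 3 (E)-4-[3-(benzyloxy)-4-methoxyphenyl]-3-(methoxycarbonyl)but-3-enoic acid
Product: 4 (3R)-4-[3-(benzyloxy)-4-methoxyphenyl]-3-(methoxycarbonyl)butanoic acid
Conditions: H2 (5 bar), [Rh(cod)((S,S)-Et-DuPHOS)]BF4 (cat.), NaOMe (cat.), MeOH, rt
Reagents that add atoms: none
Why: Rhodium–bisphospholane asymmetric hydrogenation of an itaconate-type half-ester: carboxylate and alkene chelate the metal, hydrogen is delivered to one face and C4 is set as R under catalyst control, E and Z alkenes converging on the same product.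

Step 3
Reactants: 4 (3R)-4-[3-(benzyloxy)-4-methoxyphenyl]-3-(methoxycarbonyl)butanoic acid
Product: 5 4-tert-butyl 1-methyl (2R)-2-[3-(benzyloxy)-4-methoxybenzyl]butanedioate
Conditions: tert-butyl 2,2,2-trichloroacetimidate, BF3·OEt2 (cat.), CH2Cl2–cyclohexane, 0 °C to rt
Reagents that add atoms: tert-butyl 2,2,2-trichloroacetimidate, CC(C)(C)OC(=N)C(Cl)(Cl)Cl
Why: Acid-catalysed O-alkylation of the carboxylic acid by a trichloroacetimidate (tert-butyl ester formation) makes the two carboxyl termini chemically different without touching the methyl ester or the benzyl ether.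

Step 4
Reactants: 5 4-tert-butyl 1-methyl (2R)-2-[3-(benzyloxy)-4-methoxybenzyl]butanedioate
Product: 6 tert-butyl (3R)-4-[3-(benzyloxy)-4-methoxyphenyl]-3-(hydroxymethyl)butanoate
Conditions: LiBH4, THF, MeOH (1 equiv), 0 °C to rt; aq NH4Cl
Reagents that add atoms: none
Why: Chemoselective borohydride reduction: LiBH4 reduces the methyl ester to the C5 carbinol while the bulky tert-butyl ester is left, under conditions too mild to epimerise C4.

Step 5
Reactants: 6 tert-butyl (3R)-4-[3-(benzyloxy)-4-methoxyphenyl]-3-(hydroxymethyl)butanoate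
Product: 7 tert-butyl (3R)-4-(3-hydroxy-4-methoxyphenyl)-3-(hydroxymethyl)butanoate
Conditions: H2 (1 bar), Pd/C, EtOAc, rt
Reagents that add atoms: none
Why: Catalytic hydrogenolysis of the aryl benzyl ether is placed here because no alkene is yet present; the tert-butyl ester and the carbinol are inert.

Step 6
Reactants: 7 tert-butyl (3R)-4-(3-hydroxy-4-methoxyphenyl)-3-(hydroxymethyl)butanoate
Product: 8 tert-butyl (3R)-4-{3-[(TBS)oxy]-4-methoxyphenyl}-3-{[(TBS)oxy]methyl}butanoate
Conditions: TBSCl, imidazole, DMF, rt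
Reagents that add atoms: tert-butyldimethylsilyl chloride, CC(C)(C)[Si](C)(C)Cl
Why: Standard silylation (silyl chloride–imidazole) caps the phenol and the C5 hydroxyl in one operation, the latter staying masked until just before the key step.

Step 7
Reactants: 8 tert-butyl (3R)-4-{3-[(TBS)oxy]-4-methoxyphenyl}-3-{[(TBS)oxy]methyl}butanoate
Product: 9 tert-butyl (3R)-2-formyl-4-{3-[(TBS)oxy]-4-methoxyphenyl}-3-{[(TBS)oxy]methyl}butanoate (C2 epimers and enol form)
Conditions: LiN(iPr)2, THF, −78 °C; HCO2Me, −78 to −20 °C; aq NH4Cl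
Reagents that add atoms: methyl formate, COC=O
Why: Crossed Claisen condensation of the tert-butyl ester enolate with a non-enolisable formate installs the future C2 as a formyl carbon; C4 is not acidic under these conditions.

Step 8
Reactants: 9 tert-butyl (3R)-2-formyl-4-{3-[(TBS)oxy]-4-methoxyphenyl}-3-{[(TBS)oxy]methyl}butanoate
Product: 10 tert-butyl (2Z,3R)-4-{3-[(TBS)oxy]-4-methoxyphenyl}-3-{[(TBS)oxy]methyl}-2-[(Ts-oxy)methylidene]butanoate
Conditions: TsCl, TMEDA, LiCl, MeCN, 0 °C
Reagents that add atoms: 4-methylbenzenesulfonyl chloride, Cc1ccc(S(=O)(=O)Cl)cc1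
Why: Chelation-controlled enol sulfonylation of a 2-formyl ester: lithium holds the enolate oxygen syn to the ester carbonyl, so O-tosylation should give the Z enol tosylate (tosyloxy cis to the ester), which fixes the later alkene geometry.

Step 9
Reactants: 11 2-methoxy-4-(4,4,5,5-tetramethyl-1,3,2-dioxaborolan-2-yl)phenol
Product: 12 tert-butyl[2-methoxy-4-(4,4,5,5-tetramethyl-1,3,2-dioxaborolan-2-yl)phenoxy]dimethylsilane
Conditions: TBSCl, imidazole, CH2Cl2, rt
Reagents that add atoms: tert-butyldimethylsilyl chloride, CC(C)(C)[Si](C)(C)Cl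
Why: Silylation of the phenol (silyl chloride–imidazole) prevents a para-phenoxide from forming in the coupling, where push–pull conjugation with the ester could let the Z enoate isomerise.

Step 10
Reactants: 10 tert-butyl (2Z,3R)-4-{3-[(TBS)oxy]-4-methoxyphenyl}-3-{[(TBS)oxy]methyl}-2-[(Ts-oxy)methylidene]butanoate; 12 tert-butyl[2-methoxy-4-(4,4,5,5-tetramethyl-1,3,2-dioxaborolan-2-yl)phenoxy]dimethylsilane
Product: 13 tert-butyl (2Z,3R)-2-({4-[(TBS)oxy]-3-methoxyphenyl}methylidene)-4-{3-[(TBS)oxy]-4-methoxyphenyl}-3-{[(TBS)oxy]methyl}butanoate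
Conditions: Pd(OAc)2 (cat.), SPhos, K3PO4, THF–H2O, 40 °C
Reagents that add atoms: none
Why: Suzuki–Miyaura coupling of an activated enol tosylate: oxidative addition of zerovalent palladium into the vinylic C–O bond, transmetalation and reductive elimination all proceed with retention, so the aryl group should end cis to the ester (Z).

Step 11
Reactants: 13 tert-butyl (2Z,3R)-2-({4-[(TBS)oxy]-3-methoxyphenyl}methylidene)-4-{3-[(TBS)oxy]-4-methoxyphenyl}-3-{[(TBS)oxy]methyl}butanoate
Product: 14 (2Z,3R)-2-({4-[(TBS)oxy]-3-methoxyphenyl}methylidene)-4-{3-[(TBS)oxy]-4-methoxyphenyl}-3-{[(TBS)oxy]methyl}butan-1-ol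
Conditions: iBu2AlH, CH2Cl2, −78 to 0 °C; aq KNaC4H4O6
Reagents that add atoms: none
Why: Hydride 1,2-reduction of the conjugated ester by iBu2AlH gives the allylic alcohol at low temperature and should leave the alkene geometry and all three silyl ethers untouched.

Step 12
Reactants: 14 (2Z,3R)-2-({4-[(TBS)oxy]-3-methoxyphenyl}methylidene)-4-{3-[(TBS)oxy]-4-methoxyphenyl}-3-{[(TBS)oxy]methyl}butan-1-ol
Product: 16 (2Z,3R)-2-[(4-acetoxy-3-methoxyphenyl)methylidene]-4-(3-acetoxy-4-methoxyphenyl)-3-{[(TBS)oxy]methyl}butan-1-ol, via bis-phenol 15 (not isolated)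
Conditions: Cs2CO3, DMF–H2O (10:1), rt; then Ac2O, 0 °C
Reagents that add atoms: acetic anhydride, CC(=O)OC(C)=O
Why: Selective desilylation followed by phenoxide O-acylation: carbonate in wet DMF cleaves aryl silyl ethers far faster than the alkyl one, and the caesium phenoxides are acetylated much faster than the neutral primary alcohol, so both phenols are re-capped as electron-withdrawing acetates in one flask.

Step 13
Reactants: 16 (2Z,3R)-2-[(4-acetoxy-3-methoxyphenyl)methylidene]-4-(3-acetoxy-4-methoxyphenyl)-3-{[(TBS)oxy]methyl}butan-1-ol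
Product: 17 {(2S,3R)-3-(4-acetoxy-3-methoxyphenyl)-2-[(2S)-1-(3-acetoxy-4-methoxyphenyl)-3-[(TBS)oxy]propan-2-yl]oxiran-2-yl}methanol
Conditions: Ti(OiPr)4 (1 equiv), L-(+)-diisopropyl tartrate, tBuOOH, 4 Å molecular sieves, CH2Cl2, −20 °C
Reagents that add atoms: tert-butyl hydroperoxide, CC(C)(C)OO
Why: Katsuki–Sharpless asymmetric epoxidation: the titanium–tartrate complex binds the allylic hydroxyl and delivers the peroxide oxygen to one alkene face, L-(+)-tartrate giving the (2S,3R)-oxiranylmethanol series from Z-3-aryl allylic alcohols, so C3 should be set S and C2 R with aryl cis to the hydroxymethyl arm, and attack on the other face would give a separable diastereomer because C4 is already fixed.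

Step 14
Reactants: 17 {(2S,3R)-3-(4-acetoxy-3-methoxyphenyl)-2-[(2S)-1-(3-acetoxy-4-methoxyphenyl)-3-[(TBS)oxy]propan-2-yl]oxiran-2-yl}methanol
Product: 18 {(2S,3R)-3-(4-acetoxy-3-methoxyphenyl)-2-[(2S)-1-(3-acetoxy-4-methoxyphenyl)-3-[(TBS)oxy]propan-2-yl]oxiran-2-yl}methyl 4-methylbenzenesulfonate
Conditions: TsCl, Et3N, Me3N·HCl (cat.), CH2Cl2, 0 °C
Reagents that add atoms: 4-methylbenzenesulfonyl chloride, Cc1ccc(S(=O)(=O)Cl)cc1
Why: Amine-mediated sulfonylation of the only free hydroxyl turns the epoxide's hydroxymethyl arm into the leaving group; the non-aqueous amine base avoids Payne rearrangement, and the aryl acetates are spared because no acyl-transfer catalyst is present.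

Step 15
Reactants: 18 {(2S,3R)-3-(4-acetoxy-3-methoxyphenyl)-2-[(2S)-1-(3-acetoxy-4-methoxyphenyl)-3-[(TBS)oxy]propan-2-yl]oxiran-2-yl}methyl 4-methylbenzenesulfonate
Product: 19 {(2S,3R)-3-(4-acetoxy-3-methoxyphenyl)-2-[(2S)-1-(3-acetoxy-4-methoxyphenyl)-3-hydroxypropan-2-yl]oxiran-2-yl}methyl 4-methylbenzenesulfonate
Conditions: HF·pyridine, pyridine, THF, 0 °C
Reagents that add atoms: none
Why: Fluoride-mediated desilylation with pyridine-buffered HF frees the C5 hydroxyl under mildly acidic, non-nucleophilic conditions, so no alkoxide is formed next to the tosylate and the aryl acetates should stay on.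

Step 16
Reactants: 19 {(2S,3R)-3-(4-acetoxy-3-methoxyphenyl)-2-[(2S)-1-(3-acetoxy-4-methoxyphenyl)-3-hydroxypropan-2-yl]oxiran-2-yl}methyl 4-methylbenzenesulfonate
Product: 21 (3S,4S,7S)-4-(4-acetoxy-3-methoxyphenyl)-7-(3-acetoxy-4-methoxybenzyl)-1,5-dioxaspiro[2.4]heptane, via hydroxy tosylate 20 (not isolated)
Conditions: camphorsulfonic acid (0.1 equiv), CH2Cl2, −20 to 0 °C; then DBU (2 equiv), 0 °C to rt
Reagents that add atoms: none
Why: Camphorsulfonic acid protonates the oxirane oxygen and the C5 hydroxyl attacks benzylic C2 from the side opposite the breaking C2–O bond (borderline SN2) to give hydroxy tosylate 20; DBU then lets the C3 hydroxyl, whose C3–O bond is never broken, displace the primary tosylate and close the oxirane of 21. The closest known reactions are the acid-mediated endo cyclisation of hydroxy aryl epoxides to 2-aryl-3-hydroxytetrahydrofurans and the base closure of 1,2-hydroxy sulfonates to epoxides. The tetrahydrofuran closes 5-endo-tet at the epoxide, preferred over the 4-exo path because C2 is benzylic and the exo path would give an oxetane, and the spiro-oxirane closes 3-exo-tet. C2 is set by inversion of the R-configured epoxide carbon, so its configuration derives from the Sharpless step and the Z alkene geometry, while C3 and C4 are carried through unchanged. The step needs attack at C2 with clean inversion and not through a free benzylic cation: the para-acetoxy group keeps the arene from stabilising a cation, the acid is catalytic and cold, and the base is added only after the acid stage so that a C5 alkoxide never meets the tosylate (which would close a 5-exo-tet ether instead).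

Step 17
Reactants: 21 (3S,4S,7S)-4-(4-acetoxy-3-methoxyphenyl)-7-(3-acetoxy-4-methoxybenzyl)-1,5-dioxaspiro[2.4]heptane
Product: 22 (3S,4S,7S)-4-(4-hydroxy-3-methoxyphenyl)-7-(3-hydroxy-4-methoxybenzyl)-1,5-dioxaspiro[2.4]heptane
Conditions: K2CO3 (cat.), MeOH, 0 °C
Reagents that add atoms: none
Why: Base-catalysed transesterification (Zemplén-type methanolysis) removes both aryl acetates at 0 °C, conditions under which the oxirane, the benzylic ether and the three stereocentres are expected to stay intact.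

Compound list
1 | 3-(benzyloxy)-4-methoxybenzaldehyde | COc1ccc(C=O)cc1OCc1ccccc1 | starting material
2 | dimethyl succinate | COC(=O)CCC(=O)OC | starting material
3 | (E)-4-[3-(benzyloxy)-4-methoxyphenyl]-3-(methoxycarbonyl)but-3-enoic acid | COC(=O)/C(CC(=O)O)=C/c1ccc(OC)c(OCc2ccccc2)c1 | intermediate
4 | (3R)-4-[3-(benzyloxy)-4-methoxyphenyl]-3-(methoxycarbonyl)butanoic acid | COc1ccc(C[C@H](CC(=O)O)C(=O)OC)cc1OCc1ccccc1 | intermediate
5 | 4-tert-butyl 1-methyl (2R)-2-[3-(benzyloxy)-4-methoxybenzyl]butanedioate | COc1ccc(C[C@H](CC(=O)OC(C)(C)C)C(=O)OC)cc1OCc1ccccc1 | intermediate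
6 | tert-butyl (3R)-4-[3-(benzyloxy)-4-methoxyphenyl]-3-(hydroxymethyl)butanoate | COc1ccc(C[C@H](CC(=O)OC(C)(C)C)CO)cc1OCc1ccccc1 | intermediate
7 | tert-butyl (3R)-4-(3-hydroxy-4-methoxyphenyl)-3-(hydroxymethyl)butanoate | COc1ccc(C[C@H](CC(=O)OC(C)(C)C)CO)cc1O | intermediate
8 | tert-butyl (3R)-4-{3-[(TBS)oxy]-4-methoxyphenyl}-3-{[(TBS)oxy]methyl}butanoate | COc1ccc(C[C@H](CC(=O)OC(C)(C)C)CO[Si](C)(C)C(C)(C)C)cc1O[Si](C)(C)C(C)(C)C | intermediate
9 | tert-butyl (3R)-2-formyl-4-{3-[(TBS)oxy]-4-methoxyphenyl}-3-{[(TBS)oxy]methyl}butanoate (C2 epimers and enol form) | COc1ccc(C[C@H](C(C=O)C(=O)OC(C)(C)C)CO[Si](C)(C)C(C)(C)C)cc1O[Si](C)(C)C(C)(C)C | intermediate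
10 | tert-butyl (2Z,3R)-4-{3-[(TBS)oxy]-4-methoxyphenyl}-3-{[(TBS)oxy]methyl}-2-[(Ts-oxy)methylidene]butanoate | COc1ccc(C[C@H](/C(=C/OS(=O)(=O)c2ccc(C)cc2)C(=O)OC(C)(C)C)CO[Si](C)(C)C(C)(C)C)cc1O[Si](C)(C)C(C)(C)C | intermediate
11 | 2-methoxy-4-(4,4,5,5-tetramethyl-1,3,2-dioxaborolan-2-yl)phenol | COc1cc(B2OC(C)(C)C(C)(C)O2)ccc1O | starting material
12 | tert-butyl[2-methoxy-4-(4,4,5,5-tetramethyl-1,3,2-dioxaborolan-2-yl)phenoxy]dimethylsilane | COc1cc(B2OC(C)(C)C(C)(C)O2)ccc1O[Si](C)(C)C(C)(C)C | intermediate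
13 | tert-butyl (2Z,3R)-2-({4-[(TBS)oxy]-3-methoxyphenyl}methylidene)-4-{3-[(TBS)oxy]-4-methoxyphenyl}-3-{[(TBS)oxy]methyl}butanoate | COc1ccc(C[C@H](/C(=C/c2ccc(O[Si](C)(C)C(C)(C)C)c(OC)c2)C(=O)OC(C)(C)C)CO[Si](C)(C)C(C)(C)C)cc1O[Si](C)(C)C(C)(C)C | intermediate
14 | (2Z,3R)-2-({4-[(TBS)oxy]-3-methoxyphenyl}methylidene)-4-{3-[(TBS)oxy]-4-methoxyphenyl}-3-{[(TBS)oxy]methyl}butan-1-ol | COc1ccc(C[C@H](/C(CO)=C/c2ccc(O[Si](C)(C)C(C)(C)C)c(OC)c2)CO[Si](C)(C)C(C)(C)C)cc1O[Si](C)(C)C(C)(C)C | intermediate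
15 | (2Z,3R)-2-[(4-hydroxy-3-methoxyphenyl)methylidene]-4-(3-hydroxy-4-methoxyphenyl)-3-{[(TBS)oxy]methyl}butan-1-ol | COc1ccc(C[C@H](/C(CO)=C/c2ccc(O)c(OC)c2)CO[Si](C)(C)C(C)(C)C)cc1O | intermediate
16 | (2Z,3R)-2-[(4-acetoxy-3-methoxyphenyl)methylidene]-4-(3-acetoxy-4-methoxyphenyl)-3-{[(TBS)oxy]methyl}butan-1-ol | COc1ccc(C[C@H](/C(CO)=C/c2ccc(OC(C)=O)c(OC)c2)CO[Si](C)(C)C(C)(C)C)cc1OC(C)=O | intermediate
17 | {(2S,3R)-3-(4-acetoxy-3-methoxyphenyl)-2-[(2S)-1-(3-acetoxy-4-methoxyphenyl)-3-[(TBS)oxy]propan-2-yl]oxiran-2-yl}methanol | CC(C)(C)[Si](C)(C)OC[C@H](Cc1ccc(OC)c(OC(C)=O)c1)[C@@]1(CO)O[C@@H]1c1ccc(OC(C)=O)c(OC)c1 | intermediate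
18 | {(2S,3R)-3-(4-acetoxy-3-methoxyphenyl)-2-[(2S)-1-(3-acetoxy-4-methoxyphenyl)-3-[(TBS)oxy]propan-2-yl]oxiran-2-yl}methyl 4-methylbenzenesulfonate | CC(C)(C)[Si](C)(C)OC[C@H](Cc1ccc(OC)c(OC(C)=O)c1)[C@@]1(COS(=O)(=O)c2ccc(C)cc2)O[C@@H]1c1ccc(OC(C)=O)c(OC)c1 | intermediate
19 | {(2S,3R)-3-(4-acetoxy-3-methoxyphenyl)-2-[(2S)-1-(3-acetoxy-4-methoxyphenyl)-3-hydroxypropan-2-yl]oxiran-2-yl}methyl 4-methylbenzenesulfonate | OC[C@H](Cc1ccc(OC)c(OC(C)=O)c1)[C@@]1(COS(=O)(=O)c2ccc(C)cc2)O[C@@H]1c1ccc(OC(C)=O)c(OC)c1 | intermediate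
20 | [(2S,3S,4S)-2-(4-acetoxy-3-methoxyphenyl)-4-(3-acetoxy-4-methoxybenzyl)-3-hydroxytetrahydrofuran-3-yl]methyl 4-methylbenzenesulfonate | COc1ccc(C[C@H]2CO[C@@H](c3ccc(OC(C)=O)c(OC)c3)[C@@]2(O)COS(=O)(=O)c2ccc(C)cc2)cc1OC(C)=O | intermediate
21 | (3S,4S,7S)-4-(4-acetoxy-3-methoxyphenyl)-7-(3-acetoxy-4-methoxybenzyl)-1,5-dioxaspiro[2.4]heptane | COc1ccc(C[C@H]2CO[C@@H](c3ccc(OC(C)=O)c(OC)c3)[C@@]23CO3)cc1OC(C)=O | intermediate
22 | (3S,4S,7S)-4-(4-hydroxy-3-methoxyphenyl)-7-(3-hydroxy-4-methoxybenzyl)-1,5-dioxaspiro[2.4]heptane | COc1ccc(C[C@H]2CO[C@@H](c3ccc(O)c(OC)c3)[C@@]23CO3)cc1O | target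

Total step count: 17. Longest linear sequence: 16 steps (steps 1 to 8 and 10 to 17); step 9 is a one-step side branch.

Steps most likely to fail

Step 16 (key step). The protonated benzylic epoxide may ionise before the C5 oxygen arrives, which would erode the inversion at C2 or divert material into a 1,2-shift to a carbonyl compound. The fallback sets out from 17 and removes the tosylate from the acid stage altogether. The silyl ether is cleaved first (HF·pyridine, pyridine, THF) to give the epoxy diol F1. Ti(OiPr)4 in CH2Cl2 then binds the oxiranylmethanol and directs the tethered C5 hydroxyl to the distal, benzylic epoxide carbon, which is the known titanium-assisted opening of 2,3-epoxy alcohols at the carbon remote from the carbinol. This should give the tetrahydrofuran diol F2 with inversion at C2. Sulfonylation of the primary hydroxyl in the presence of the tertiary one (TsCl, Et3N, CH2Cl2, 0 °C) returns to the route at 20, which DBU closes to 21 as in the second half of step 16.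

Step 13. Oxygen transfer to a hindered, Z-configured and 2-branched styrenyl alcohol may be slow and insufficiently face-selective, possibly in a mismatched pairing with C4, and the titanium alkoxide may exchange the aryl acetates or open the product. The fallback sets out from 16 and gives up reagent control: hydroxyl-guided peracid epoxidation (m-CPBA, NaHCO3 buffer, CH2Cl2, 0 °C; Henbest-type) keeps the cis geometry but attacks both faces. Compound 17 is then separated by chromatography from its (2R,3S)-oxirane diastereomer F3, which is possible because the fixed C4 centre makes the two diastereomers and not enantiomers. The route is rejoined at 17.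

Step 8. Chelation control in the enol sulfonylation may be incomplete, giving E/Z mixtures, or geometry may leak in the coupling that follows. The fallback sets out from 8 and builds the alkene by condensation and isomerisation. The lithium enolate of 8 is added to 4-[(tert-butyldimethylsilyl)oxy]-3-methoxybenzaldehyde (a catalogue aldehyde, COc1cc(C=O)ccc1O[Si](C)(C)C(C)(C)C) to give the aldol adduct F4 as a diastereomer mixture. Mesylation (MsCl, Et3N) gives the mesylate F5, which is not isolated, and DBU eliminates it to the thermodynamically preferred E enoate F6. Triplet-sensitised E-to-Z photoisomerisation (thioxanthone, 365–400 nm) followed by chromatographic separation, with recycling of F6, then delivers the Z enoate and rejoins the route at 13.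

Further compounds
F1 | step 16 | {(2S,3R)-3-(4-acetoxy-3-methoxyphenyl)-2-[(2S)-1-(3-acetoxy-4-methoxyphenyl)-3-hydroxypropan-2-yl]oxiran-2-yl}methanol | OC[C@H](Cc1ccc(OC)c(OC(C)=O)c1)[C@@]1(CO)O[C@@H]1c1ccc(OC(C)=O)c(OC)c1
F2 | step 16 | (2S,3S,4S)-2-(4-acetoxy-3-methoxyphenyl)-4-(3-acetoxy-4-methoxybenzyl)-3-(hydroxymethyl)tetrahydrofuran-3-ol | COc1ccc(C[C@H]2CO[C@@H](c3ccc(OC(C)=O)c(OC)c3)[C@@]2(O)CO)cc1OC(C)=O
F3 | step 13 | {(2R,3S)-3-(4-acetoxy-3-methoxyphenyl)-2-[(2S)-1-(3-acetoxy-4-methoxyphenyl)-3-[(TBS)oxy]propan-2-yl]oxiran-2-yl}methanol | CC(C)(C)[Si](C)(C)OC[C@H](Cc1ccc(OC)c(OC(C)=O)c1)[C@]1(CO)O[C@H]1c1ccc(OC(C)=O)c(OC)c1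
F4 | step 8 | tert-butyl (3R)-2-(hydroxy{4-[(TBS)oxy]-3-methoxyphenyl}methyl)-4-{3-[(TBS)oxy]-4-methoxyphenyl}-3-{[(TBS)oxy]methyl}butanoate (diastereomer mixture) | COc1ccc(C[C@H](C(C(O)c2ccc(O[Si](C)(C)C(C)(C)C)c(OC)c2)C(=O)OC(C)(C)C)CO[Si](C)(C)C(C)(C)C)cc1O[Si](C)(C)C(C)(C)C
F5 | step 8 | tert-butyl (3R)-2-[(methanesulfonyloxy){4-[(TBS)oxy]-3-methoxyphenyl}methyl]-4-{3-[(TBS)oxy]-4-methoxyphenyl}-3-{[(TBS)oxy]methyl}butanoate | COc1ccc(C[C@H](C(C(OS(C)(=O)=O)c2ccc(O[Si](C)(C)C(C)(C)C)c(OC)c2)C(=O)OC(C)(C)C)CO[Si](C)(C)C(C)(C)C)cc1O[Si](C)(C)C(C)(C)C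
F6 | step 8 | tert-butyl (2E,3R)-2-({4-[(TBS)oxy]-3-methoxyphenyl}methylidene)-4-{3-[(TBS)oxy]-4-methoxyphenyl}-3-{[(TBS)oxy]methyl}butanoate | COc1ccc(C[C@H](/C(=C\c2ccc(O[Si](C)(C)C(C)(C)C)c(OC)c2)C(=O)OC(C)(C)C)CO[Si](C)(C)C(C)(C)C)cc1O[Si](C)(C)C(C)(C)C
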